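## Structural features

The target is a benzophenone without stereocentres, in which an unsubstituted phenyl ring (ring B) and a fully substituted benzene ring (ring A) are joined only through the ketone carbon. Numbered from the benzoyl-bearing carbon, ring A carries OH at C2, prenyl at C3, OMe at C4, prenyl at C5 and OMe at C6, so it is a phloroglucinol core in which one of three oxygens is free and hydrogen-bonded to the ketone. The ketone is non-enolisable and flanked by two ortho oxygen substituents, so it is hindered and fairly inert. The fragile parts are the two trisubstituted prenyl alkenes; the C3 prenyl is ortho to the free phenol, so protic acid, Lewis acid or electrophilic halogen would close a 2,2-dimethylchroman or add across the double bonds. The real difficulty is regiochemical: exactly one oxygen must stay unmethylated beside the acyl group, and two linear (not reverse) prenyl groups must sit on the carbons between the oxygens. The key step exploits the contiguous triad C6(OMe)–C1(benzoyl)–C2(OH): C1 and C2 are the two carbons of an aryne triple bond, and the methoxy group on C6 decides which one receives oxygen and which the acyl group. Once the triad is set, C3 and C5 are the only C–H positions left on ring A, so the prenyl groups can be placed without any question of site.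

## Logic of the disconnections

**15 to 12 and 13.** The two aryl–CH2 bonds at C3 and C5 are cut first. The prenyl groups are the only acid- and electrophile-sensitive parts, and they are identical, so they should arrive last, together, under basic conditions. This reduces 15 to dihalide 12 and two equivalents of allylboron reagent 13. The forward step must couple twice at hindered, electron-rich C–Br bonds beside a free phenol and deliver the allyl unit through its unsubstituted terminus both times; it passes through the mono-coupled bromide 14.

**12 to 10.** The C3–Br and C5–Br bonds are cut. In 10 these are the only unsubstituted carbons of ring A, and both are activated by three oxygen substituents, so halogenation needs no regiocontrol; ring B is deactivated by the carbonyl group. The forward step only has to run to completion through monobromide 11 without oxidising the phenol.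

**10 to 6 and 7.** The C2–O bond and the C1–C(=O) bond are cut together. This removes the benzoyl group and the free hydroxyl in one move and leads back to aryne 8, which carries only the two methoxy groups, and to acid 7, which supplies both the oxygen and the acyl carbon. The simplification is large, because the one-oxygen-in-three problem disappears: the free OH is created where it is needed. The forward step must add the carboxylate oxygen to the aryne carbon remote from the methoxy group, and acyl transfer within aryl anion 9 must outrun its protonation.

**6 to 2.** The C2–Si bond and the O–S bond are cut. The silicon is placed by an oxygen-to-carbon silyl shift, so the ortho-halophenol 2 already contains all the positional information. The forward sequence runs through silyl ether 3, aryllithium 4 and phenoxide 5 in one flask; it demands fast halogen–lithium exchange at low temperature and clean trapping of a hindered phenoxide.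

**2 to 1.** The C2–Br bond is cut, leading to the symmetrical phenol 1, in which the two positions ortho to the hydroxyl are equivalent. The forward step must choose an ortho position over the para position between the two methoxy groups and must stop after one substitution.

## Other disconnections considered

Alternative 1: benzannulation. Ring A is cut at C2–C3 and C4–C5. Heating 3-methoxy-2-(3-methylbut-2-en-1-yl)cyclobut-2-en-1-one A3 with 1-methoxy-5-methylhex-4-en-1-yne A2 would open the four-membered ring to a vinylketene, add the alkyne by [2+2], reopen, close by six-electron electrocyclisation and tautomerise to 3,5-dimethoxy-2,4-bis(3-methylbut-2-en-1-yl)phenol A1. Cyclobutenone A3 would itself come from alkyne A2 and ketene A4, so one alkyne serves twice.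
- In its favour: the substitution pattern follows from connectivity. Both prenyl groups arrive as intact chains, so there is no halogenation, no palladium and no question of linear against branched attachment. On this point it is better than the chosen plan.
- Against it: A2 is a sensitive, volatile 1-alkoxyalkyne and A4 is a toxic gas. A3 is a vinylogous ester and is expected to open less readily than simple cyclobutenones. Most seriously, the benzoyl group is still missing: A1 must be acylated at its last C–H with both prenyl groups present and a phenol ortho to one of them. Friedel–Crafts conditions would threaten chroman closure, so an O-benzoylation and Fries-type shift would be needed.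
- Comparison: structurally it builds ring A where the chosen plan buys it. Mechanistically it relies on a pericyclic cascade with inherent regiocontrol, against a polar aryne addition steered by one methoxy group. The step count is about equal (five to six operations), but the hardest bond, acyl next to OH, is postponed to the stage where the molecule is most fragile; in the chosen plan it is made first on a robust substrate.

Alternative 2: biomimetic Claisen folding. The C1–C6 ring bond is cut. Methyl 2,4-bis(3-methylbut-2-en-1-yl)-3,5,7-trioxo-7-phenylheptanoate A6, with Mg(OMe)2 in methanol, would cyclise by attack of the methylene between the benzoyl group and the next ketone on the ester carbonyl, and enolise to 2,4,6-trihydroxy-3,5-bis(3-methylbut-2-en-1-yl)benzophenone A5. Two O-methylations of A5 would then be needed to reach 15.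
- In its favour: one C–C bond closes the ring with every carbon substituent already in place, using no transition metal and no halogen. In convergence on the carbon skeleton it is the equal of the chosen plan or better. The competing aldol mode of folding would place the ester and a prenyl group on one ring carbon, which cannot aromatise, so the Claisen mode should dominate.
- Against it: A6 is a polyketo ester with many tautomers and two irrelevant stereocentres. Its assembly by repeated acylation of prenylated dicarbonyl anions would be longer than the whole chosen route, and lactonisation to pyranones competes. The decisive weakness lies after the key step: A5 has three hydroxyls, two of them equivalent and chelated. The methylation must take the C4 hydroxyl and exactly one chelated hydroxyl, while C-methylation at the prenyl-bearing carbons, a typical path of acylphloroglucinols, would dearomatise the ring.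
- Comparison: the chosen plan carries the two methyl ethers from the first compound and creates the single free hydroxyl in the key step, so oxygen differentiation never arises. Mechanistically both key steps are acyl transfers to carbon. In step economy the alternative is expected to be longer.

Alternative 3: fluorine placeholders. The C4–O and C6–O bonds are cut. 4,6-Difluoro-2-methoxy-3,5-bis(3-methylbut-2-en-1-yl)benzophenone A8 would be assembled from 3,5-difluoroanisole A9 by three successive fluorine-directed lithiations, trapped with prenyl and benzoyl electrophiles. NaOMe in hot DMSO would then displace both fluorides of A8 to give 2,4,6-trimethoxy-3,5-bis(3-methylbut-2-en-1-yl)benzophenone A7. Removal of one of the two equivalent ortho methyl groups of A7 would give 15.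
- In its favour: A9 is a cheap arene whose lithiation sites are fixed by the acidity of the positions next to fluorine. Prenylation of an arylmetal with an allylic halide gives the linear group reliably, and no free phenol exists until the last step. The step count from A9 is about equal to the chosen plan, and the prenyl regiochemistry is at least as secure.
- Against it: both fluorides of A8 are flanked by carbon substituents, and the di-ortho-substituted ketone is twisted out of conjugation, so activation for substitution is weak; the first methoxy group deactivates the ring further for the second. Hot methoxide in DMSO could move the prenyl double bonds into conjugation with ring A or cleave the non-enolisable ketone. The final demethylation of A7 needs a boron or aluminium Lewis acid, which endangers the prenyl alkenes and would free a hydroxyl ortho to a prenyl group under acid, the conditions for chroman closure.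
- Comparison: the alternative installs carbon first and oxygen last, and the chosen plan does the opposite. The chosen order keeps acids and forcing nucleophiles away from the prenyl groups altogether, which is the main reason for preferring it.

Key step: step 3

**Remarks on the chemistry**
- Silyl triflate 6, aryne 8 and insertion product 10 are mutually consistent and map onto ring A of 15 without any change of structure. The triflate-bearing carbon becomes C2, the silicon-bearing carbon becomes C1, and the two methoxy groups end at C6 and C4.
- The aryne precursor is deliberately kept to the two methoxy groups. A bromine or a prenyl group on the carbon next to the oxygen-accepting aryne terminus would oppose the directing effect of the methoxy group.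
- Two design choices are made around the key step. The precursor is made in two operations by a one-flask silylation, silyl shift and triflation. The prenyl groups are introduced with an allylboronate, which avoids organotin reagents and the O- against C-alkylation ambiguity of a phenoxide prenylation.
- Assumption: prenylboronic acid pinacol ester 13 is purchased.
- Step 3 is run in a pressure-rated vessel behind a shield.

## Route

Step 1
Reactants: 1 3,5-dimethoxyphenol
Product: 2 2-bromo-3,5-dimethoxyphenol
Conditions: NBS (1.0 equiv), CH2Cl2, −78 °C to rt
Reagents that add atoms: N-bromosuccinimide, O=C1CCC(=O)N1Br
Why: Electrophilic aromatic bromination; in a non-polar solvent the hydrogen-bonded phenol should deliver bromine to an ortho position (C2 and C6 are equivalent), the para position between two methoxy groups being the more hindered, and one equivalent at low temperature limits a second substitution.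

Step 2
Reactants: 2 2-bromo-3,5-dimethoxyphenol
Product: 6 3,5-dimethoxy-2-(trimethylsilyl)phenyl trifluoromethanesulfonate, via (2-bromo-3,5-dimethoxyphenoxy)trimethylsilane 3 (not isolated), via (2-lithio-3,5-dimethoxyphenoxy)trimethylsilane 4 (not isolated), via lithium 3,5-dimethoxy-2-(trimethylsilyl)phenoxide 5 (not isolated)
Conditions: HMDS, THF, 70 °C, then volatiles removed; n-BuLi, THF, −100 to −80 °C; Tf2O, −100 to −80 °C; aq NaHCO3
Reagents that add atoms: hexamethyldisilazane, C[Si](C)(C)N[Si](C)(C)C; trifluoromethanesulfonic anhydride, O=S(=O)(OS(=O)(=O)C(F)(F)F)C(F)(F)F
Why: O-silylation gives 3, bromine–lithium exchange gives 4, and a 1,3 oxygen-to-carbon silyl shift (retro-Brook rearrangement), driven by formation of the phenoxide, gives 5, which is triflated on oxygen; the one-flask sequence is the standard entry to ortho-silylaryl triflates from ortho-bromophenols.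

Step 3
Reactants: 6 3,5-dimethoxy-2-(trimethylsilyl)phenyl trifluoromethanesulfonate; 7 benzoic acid
Product: 10 2-hydroxy-4,6-dimethoxybenzophenone, via 3,5-dimethoxybenzyne 8 (not isolated), via 2-(benzoyloxy)-4,6-dimethoxyphenylcesium 9 (not isolated)
Conditions: 6 (1.5 equiv), CsF (4 equiv), THF, 125 °C, sealed pressure tube; aq NH4Cl work-up
Reagents that add atoms: none
Why: Fluoride attacks the silicon of 6 and triflate leaves from the neighbouring carbon, releasing aryne 8 slowly and at low concentration. Cesium benzoate, formed from 7 and CsF, adds through oxygen to the aryne carbon that carried the triflate, the one remote from the methoxy group, to give aryl anion 9. In 9 the carbanion lies beside the methoxy group and attacks its own ester carbonyl in a four-centre 1,3 shift of the benzoyl group from oxygen to carbon; collapse of the tetrahedral adduct gives the chelated phenoxide, which is protonated to 10 on work-up. The closest known reaction type is the fluoride-triggered insertion of arynes into the C–O bond of carboxylic acids, a relative of the anionic Fries rearrangement. No ring is closed and no stereocentre is formed. The step needs regioselective addition, which the methoxy group next to the triple bond secures: it distorts the aryne so that the distal carbon is the more electrophilic, and it stabilises the developing negative charge on the proximal carbon by induction. It also needs acyl transfer to outrun protonation of 9; excess CsF keeps the acid as its carboxylate and the high temperature favours the intramolecular shift.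

Step 4
Reactants: 10 2-hydroxy-4,6-dimethoxybenzophenone
Product: 12 3,5-dibromo-2-hydroxy-4,6-dimethoxybenzophenone, via 3-bromo-2-hydroxy-4,6-dimethoxybenzophenone 11 (not isolated)
Conditions: NBS (2.1 equiv), MeCN, 0 °C to rt
Reagents that add atoms: N-bromosuccinimide, O=C1CCC(=O)N1Br
Why: Twofold electrophilic aromatic bromination at the only two free carbons of ring A, both ortho or para to three oxygen substituents, while ring B is deactivated by the carbonyl group; the first bromine is expected ortho to the hydroxyl (11), and either order of substitution converges on 12.

Step 5
Reactants: 12 3,5-dibromo-2-hydroxy-4,6-dimethoxybenzophenone; 13 4,4,5,5-tetramethyl-2-(3-methylbut-2-en-1-yl)-1,3,2-dioxaborolane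
Product: 15 2-hydroxy-4,6-dimethoxy-3,5-bis(3-methylbut-2-en-1-yl)benzophenone, via 3-bromo-2-hydroxy-4,6-dimethoxy-5-(3-methylbut-2-en-1-yl)benzophenone 14 (not isolated)
Conditions: 13 (3 equiv), PdCl2(IPent)(3-chloropyridine) (4 mol %; IPent = 1,3-bis[2,6-di(pentan-3-yl)phenyl]imidazol-2-ylidene), 5 M aq KOH, THF, 70 °C; aq NH4Cl work-up
Reagents that add atoms: none
Why: Twofold Suzuki–Miyaura coupling of an allylboronate; the bulky carbene on palladium and the two ortho substituents beside each C–Br bond should steer reductive elimination to the unsubstituted allyl terminus, giving the linear prenyl group at both carbons, and the basic medium and buffered work-up keep the ortho-prenylphenol away from acid; 14 is drawn with the first prenyl at C5, and the order of the two couplings does not affect the product.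

## Compound list

1 | 3,5-dimethoxyphenol | COc1cc(O)cc(OC)c1 | starting material
2 | 2-bromo-3,5-dimethoxyphenol | COc1cc(O)c(Br)c(OC)c1 | intermediate
3 | (2-bromo-3,5-dimethoxyphenoxy)trimethylsilane | COc1cc(O[Si](C)(C)C)c(Br)c(OC)c1 | intermediate (not isolated)
4 | (2-lithio-3,5-dimethoxyphenoxy)trimethylsilane | COc1cc(O[Si](C)(C)C)c([Li])c(OC)c1 | intermediate (not isolated)
5 | lithium 3,5-dimethoxy-2-(trimethylsilyl)phenoxide | COc1cc([O-])c([Si](C)(C)C)c(OC)c1.[Li+] | intermediate (not isolated)
6 | 3,5-dimethoxy-2-(trimethylsilyl)phenyl trifluoromethanesulfonate | COc1cc(OC)c([Si](C)(C)C)c(OS(=O)(=O)C(F)(F)F)c1 | intermediate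
7 | benzoic acid | O=C(O)c1ccccc1 | starting material
8 | 3,5-dimethoxybenzyne | COC1=CC(OC)=CC#C1 | intermediate (not isolated)
9 | 2-(benzoyloxy)-4,6-dimethoxyphenylcesium | COc1cc(OC)cc(OC(=O)c2ccccc2)[c-]1.[Cs+] | intermediate (not isolated)
10 | 2-hydroxy-4,6-dimethoxybenzophenone | COc1cc(O)c(C(=O)c2ccccc2)c(OC)c1 | intermediate
11 | 3-bromo-2-hydroxy-4,6-dimethoxybenzophenone | COc1cc(OC)c(C(=O)c2ccccc2)c(O)c1Br | intermediate (not isolated)
12 | 3,5-dibromo-2-hydroxy-4,6-dimethoxybenzophenone | COc1c(Br)c(O)c(C(=O)c2ccccc2)c(OC)c1Br | intermediate
13 | 4,4,5,5-tetramethyl-2-(3-methylbut-2-en-1-yl)-1,3,2-dioxaborolane | CC(C)=CCB1OC(C)(C)C(C)(C)O1 | starting material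
14 | 3-bromo-2-hydroxy-4,6-dimethoxy-5-(3-methylbut-2-en-1-yl)benzophenone | COc1c(Br)c(O)c(C(=O)c2ccccc2)c(OC)c1CC=C(C)C | intermediate (not isolated)
15 | 2-hydroxy-4,6-dimethoxy-3,5-bis(3-methylbut-2-en-1-yl)benzophenone | COc1c(CC=C(C)C)c(O)c(C(=O)c2ccccc2)c(OC)c1CC=C(C)C | target

## Step count and least certain steps

Total step count: 5. Longest linear sequence: 5 steps (1 to 2 to 6 to 10 to 12 to 15); 7 and 13 enter as purchased partners.

**Step 3 (key step).** The most likely failure is protonation of the aryl anion before the acyl group has moved, which would give plain O-arylation of the acid in place of insertion. Lesser risks are erosion of the regioselectivity of addition and arylation of the product phenoxide by excess aryne. The fallback makes the same two-centre pattern without an aryne. It sets out from 2, which is benzoylated (benzoyl chloride, aq NaOH, CH2Cl2) to 2-bromo-3,5-dimethoxyphenyl benzoate F1. Bromine–lithium exchange with s-BuLi in THF/Et2O at −95 °C gives 2-(benzoyloxy)-4,6-dimethoxyphenyllithium F2, which undergoes the anionic Fries shift of the benzoyl group from oxygen to the lithiated carbon on warming. Work-up returns the route at 10.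

**Step 5.** The risks are allylic transposition at palladium leading to attachment through the substituted terminus, protodeboronation of the allylboronate in hot aqueous base, and stalling after the first coupling because the phenoxide-bearing ring is electron-rich and both C–Br bonds are doubly ortho-substituted. The fallback separates C–C coupling from construction of the trisubstituted alkene. It sets out from 12, which is coupled twice under the same palladium catalysis with allylboronic acid pinacol ester, a symmetrical and smaller allyl donor, to 2-hydroxy-4,6-dimethoxy-3,5-di(prop-2-en-1-yl)benzophenone F3. Twofold olefin cross-metathesis with 2-methylbut-2-ene and RuCl2(=CHPh)(PCy3)(H2IMes), the second-generation Grubbs catalyst, in CH2Cl2 at 40 °C then converts both allyl groups into prenyl groups and returns the route at 15.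

**Step 1.** The risks are competing substitution at the position para to the hydroxyl and a second bromination of the very electron-rich ring. The fallback replaces electrophilic substitution by directed metalation and also bypasses step 2. It sets out from 1, which is converted with isopropyl isocyanate (cat. Et3N, CH2Cl2) into 3,5-dimethoxyphenyl N-(propan-2-yl)carbamate F4. N-Silylation in the flask (TBSOTf, TMEDA, Et2O) gives 3,5-dimethoxyphenyl N-[tert-butyl(dimethyl)silyl]-N-(propan-2-yl)carbamate F5. Lithiation with n-BuLi/TMEDA at −78 °C should occur between the carbamate and the neighbouring methoxy group, the site activated by both directing groups, and TMSCl gives 3,5-dimethoxy-2-(trimethylsilyl)phenyl N-[tert-butyl(dimethyl)silyl]-N-(propan-2-yl)carbamate F6. Aqueous NaHSO4 work-up removes the N-silyl group to give 3,5-dimethoxy-2-(trimethylsilyl)phenyl N-(propan-2-yl)carbamate F7. DBU and Et2NH in MeCN at 40 °C cleave the carbamate by elimination to 3,5-dimethoxy-2-(trimethylsilyl)phenol F8, which is triflated in the same flask with PhNTf2. The route is rejoined at 6.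

## Further compounds

F1 | step 3 | 2-bromo-3,5-dimethoxyphenyl benzoate | COc1cc(OC(=O)c2ccccc2)c(Br)c(OC)c1
F2 | step 3 | 2-(benzoyloxy)-4,6-dimethoxyphenyllithium | [Li]c1c(OC)cc(OC)cc1OC(=O)c1ccccc1
F3 | step 5 | 2-hydroxy-4,6-dimethoxy-3,5-di(prop-2-en-1-yl)benzophenone | COc1c(CC=C)c(O)c(C(=O)c2ccccc2)c(OC)c1CC=C
F4 | step 1 | 3,5-dimethoxyphenyl N-(propan-2-yl)carbamate | COc1cc(OC)cc(OC(=O)NC(C)C)c1
F5 | step 1 | 3,5-dimethoxyphenyl N-[tert-butyl(dimethyl)silyl]-N-(propan-2-yl)carbamate | COc1cc(OC)cc(OC(=O)N(C(C)C)[Si](C)(C)C(C)(C)C)c1
F6 | step 1 | 3,5-dimethoxy-2-(trimethylsilyl)phenyl N-[tert-butyl(dimethyl)silyl]-N-(propan-2-yl)carbamate | COc1cc(OC)c([Si](C)(C)C)c(OC(=O)N(C(C)C)[Si](C)(C)C(C)(C)C)c1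
F7 | step 1 | 3,5-dimethoxy-2-(trimethylsilyl)phenyl N-(propan-2-yl)carbamate | COc1cc(OC)c([Si](C)(C)C)c(OC(=O)NC(C)C)c1
F8 | step 1 | 3,5-dimethoxy-2-(trimethylsilyl)phenol | COc1cc(O)c([Si](C)(C)C)c(OC)c1
A1 | alternative 1 | 3,5-dimethoxy-2,4-bis(3-methylbut-2-en-1-yl)phenol | COc1cc(O)c(CC=C(C)C)c(OC)c1CC=C(C)C
A2 | alternative 1 | 1-methoxy-5-methylhex-4-en-1-yne | COC#CCC=C(C)C
A3 | alternative 1 | 3-methoxy-2-(3-methylbut-2-en-1-yl)cyclobut-2-en-1-one | COC1=C(CC=C(C)C)C(=O)C1
A4 | alternative 1 | ketene | C=C=O
A5 | alternative 2 | 2,4,6-trihydroxy-3,5-bis(3-methylbut-2-en-1-yl)benzophenone | O=C(c1ccccc1)c1c(O)c(CC=C(C)C)c(O)c(CC=C(C)C)c1O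
A6 | alternative 2 | methyl 2,4-bis(3-methylbut-2-en-1-yl)-3,5,7-trioxo-7-phenylheptanoate | COC(=O)C(CC=C(C)C)C(=O)C(CC=C(C)C)C(=O)CC(=O)c1ccccc1
A7 | alternative 3 | 2,4,6-trimethoxy-3,5-bis(3-methylbut-2-en-1-yl)benzophenone | COc1c(CC=C(C)C)c(OC)c(C(=O)c2ccccc2)c(OC)c1CC=C(C)C
A8 | alternative 3 | 4,6-difluoro-2-methoxy-3,5-bis(3-methylbut-2-en-1-yl)benzophenone | COc1c(CC=C(C)C)c(F)c(CC=C(C)C)c(F)c1C(=O)c1ccccc1
A9 | alternative 3 | 3,5-difluoroanisole | COc1cc(F)cc(F)c1
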